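**Retrosynthetic overview**

1. The strategy rests on the 2,6,6-trimethylcyclohex-2-enyl ring: its C2'=C3' alkene and its only stereocentre C1' (bearing the CH2–aryl arm, next to quaternary C6') are the retron of a [4+2] between a diene C1'–C4' and a dienophile C5'=C6'.
2. Ugonin G ⇐ pyranone ring C (O1–C2 closure after Baker–Venkataraman C2–C3 bond formation) ⇐ 2-hydroxyaryl α-(MOM-oxy) ketone ⇐ ortho-lithiation/acylation of the phloroglucinol tri-ether that carries the finished (R)-cyclohexenylmethyl group.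
3. Cyclohexene ⇐ enol triflate reduction (fixes C2'=C3') and CHO → CH3 (makes C6' achiral) ⇐ Diels–Alder adduct of a 1-(arylmethyl)-2-methyl-3-silyloxybutadiene and methacrolein (bonds C1'–C6' and C4'–C5').
4. Diene ⇐ kinetic silylation of the (E)-enone ⇐ Wittig reaction of the arylacetaldehyde ⇐ allylation/cleavage of lithiated 1-PMB-3,5-bis-MOM-phloroglucinol.
5. Ring order: cyclohexene first (step 8), pyranone ring C last (step 19); both benzene rings come from the starting materials.

Key step: step 8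

Assumption: with an open-chain (E)-1-substituted diene, boron-bound methacrolein is taken to react in the formyl-endo mode and on the face predicted by the formyl C–H···O binding model, which calls for the (R)-prolinol-derived catalyst; if the adduct proves antipodal, the (S)-catalyst is used and nothing else changes.

Abbreviations: Ar = 4-[(4-methoxybenzyl)oxy]-2,6-bis(methoxymethoxy)phenyl; C1'–C6' are the cyclohexene carbons as defined in line 1 (C2' carries the vinylic methyl).

**Route**

Step 1
Reactants: 1 phloroglucinol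
Product: 2 3,5-bis(methoxymethoxy)phenol
Conditions: MOMCl (2 equiv), i-Pr2NEt, DMF, 0 °C → rt
Reagents that add atoms: chloromethyl methyl ether, COCCl
Why: Williamson-type O-alkylation with two equivalents should give the bis-ether as the main component of a statistical mixture, separable by chromatography from the mono- and tris-ethers.

Step 2
Reactants: 2 3,5-bis(methoxymethoxy)phenol
Product: 3 1-[(4-methoxybenzyl)oxy]-3,5-bis(methoxymethoxy)benzene
Conditions: PMBCl, K2CO3, Bu4NI (cat.), DMF, 60 °C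
Reagents that add atoms: 4-methoxybenzyl chloride, COc1ccc(CCl)cc1
Why: Williamson etherification of the one remaining phenol gives the oxygen that later becomes O1 a protecting group orthogonal to the two MOM ethers.

Step 3
Reactants: 3 1-[(4-methoxybenzyl)oxy]-3,5-bis(methoxymethoxy)benzene; 4 allyl bromide
Product: 6 2-allyl-5-[(4-methoxybenzyl)oxy]-1,3-bis(methoxymethoxy)benzene, via aryllithium 5 (not isolated)
Conditions: n-BuLi, TMEDA, THF, 0 °C; CuBr·SMe2 (10 mol%), allyl bromide, −78 °C → rt
Reagents that add atoms: none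
Why: Directed ortho-metalation should favour the C–H flanked by both OMOM groups, since both acetal oxygens chelate lithium (the product from the OMOM/OPMB-flanked site is a separable minor isomer), and copper-catalysed allylation of the aryllithium then forms the aryl–CH2 bond.

Step 4
Reactants: 6 2-allyl-5-[(4-methoxybenzyl)oxy]-1,3-bis(methoxymethoxy)benzene
Product: 8 2-Ar-acetaldehyde, via 1,2-diol 7 (not isolated)
Conditions: OsO4 (2 mol%), NaIO4, 2,6-lutidine, dioxane/H2O, rt
Reagents that add atoms: osmium tetroxide, O=[Os](=O)(=O)=O (oxygen carrier); sodium periodate, [Na+].[O-]I(=O)(=O)=O; water, O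
Why: Lemieux–Johnson dihydroxylation/periodate cleavage shortens the allyl group to the arylacetaldehyde without exposing the electron-rich arene and the PMB ether to ozone.

Step 5
Reactants: 9 3-bromobutan-2-one; 10 triphenylphosphine
Product: 12 3-(triphenyl-λ5-phosphanylidene)butan-2-one, via phosphonium bromide 11 (not isolated)
Conditions: PPh3, toluene, 80 °C; then 2 M NaOH, CH2Cl2, rt
Reagents that add atoms: none
Why: SN2 quaternisation of the α-bromo ketone followed by deprotonation gives the stabilised acyl ylide.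

Step 6
Reactants: 8 2-Ar-acetaldehyde; 12 3-(triphenyl-λ5-phosphanylidene)butan-2-one
Product: 13 (E)-5-Ar-3-methylpent-3-en-2-one
Conditions: toluene, 90 °C
Reagents that add atoms: none
Why: Wittig olefination with an α-methyl-substituted stabilised ylide is (E)-selective, and the enone is not expected to slip into conjugation with the arene because the two ortho OMOM groups twist a styrene out of plane.

Step 7
Reactants: 13 (E)-5-Ar-3-methylpent-3-en-2-one
Product: 15 (E)-{[5-Ar-3-methylpenta-1,3-dien-2-yl]oxy}triisopropylsilane, via lithium dienolate 14 (not isolated)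
Conditions: LDA, THF, −78 °C; TIPSOTf, −78 → −20 °C
Reagents that add atoms: triisopropylsilyl trifluoromethanesulfonate, CC(C)[Si](C(C)C)(C(C)C)OS(=O)(=O)C(F)(F)F
Why: Kinetic deprotonation of the α'-methyl group of the enone gives the cross-conjugated dienolate, whose O-silylation delivers the 2-silyloxydiene with the (E)-C1'=C2' geometry intact (TIPS is chosen over smaller silyl groups because it tolerates the cationic Lewis acid of step 8).

Step 8
Reactants: 15 (E)-{[5-Ar-3-methylpenta-1,3-dien-2-yl]oxy}triisopropylsilane; 16 methacrolein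
Product: 17 (1R,2S)-2-(Ar-methyl)-1,3-dimethyl-4-[(triisopropylsilyl)oxy]cyclohex-3-ene-1-carbaldehyde
Conditions: (R)-o-tolyl-CBS oxazaborolidine (20 mol%), Tf2NH (18 mol%), CH2Cl2, −78 °C
Reagents that add atoms: none
Why: The triflimide-protonated oxazaborolidine binds methacrolein at boron (s-trans enal, formyl C–H···O contact) and lowers its LUMO, and the diene adds in a concerted, asynchronous [4+2] cycloaddition, the closest known reaction type being the oxazaborolidinium-catalysed Diels–Alder reaction of 2-silyloxydienes with α-substituted acroleins. The six-membered carbocycle closes in the cycloaddition itself, by suprafacial union of the s-cis diene C1'–C4' with the C5'=C6' π bond, so that C4'–C5' and C1'–C6' form in one step. C6' is set by the catalyst, whose aryl group covers one face of the bound enal, and C1' is set relative to C6' by the formyl-endo transition state together with the (E) geometry of C1'=C2', which places formyl and arylmethyl cis. Regioselectivity is secured by the substrate, because the silyloxy group on C3' and the alkyl group on C1' both raise the HOMO coefficient at C4', which therefore bonds to the enal CH2. The step needs face and endo/exo selectivity together, since C6' is later made achiral; any exo diastereomer is therefore removed by chromatography at this stage, before the two adducts would turn into enantiomers.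

Step 9
Reactants: 17 (1R,2S)-2-(Ar-methyl)-1,3-dimethyl-4-[(triisopropylsilyl)oxy]cyclohex-3-ene-1-carbaldehyde
Product: 19 (3S,4R)-3-(Ar-methyl)-4-formyl-2,4-dimethylcyclohex-1-en-1-yl trifluoromethanesulfonate, via caesium enolate 18 (not isolated)
Conditions: CsF, PhNTf2, DME, 23 °C
Reagents that add atoms: N-phenylbis(trifluoromethanesulfonimide), O=S(=O)(N(c1ccccc1)S(=O)(=O)C(F)(F)F)C(F)(F)F
Why: Fluoride cleaves the Si–O bond and the regiodefined enolate is triflated on oxygen (silyl enol ether to enol triflate exchange), so the C2'=C3' position from the cycloaddition is kept, while the formyl group is non-enolisable and neopentylic and should not interfere.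

Step 10
Reactants: 19 (3S,4R)-3-(Ar-methyl)-4-formyl-2,4-dimethylcyclohex-1-en-1-yl trifluoromethanesulfonate
Product: 20 (1R,2S)-2-(Ar-methyl)-1,3-dimethylcyclohex-3-ene-1-carbaldehyde
Conditions: Pd(OAc)2 (5 mol%), PPh3 (10 mol%), HCO2H, Et3N, DMF, 60 °C
Reagents that add atoms: none
Why: Palladium-catalysed formate reduction of the enol triflate (oxidative addition, formate decarboxylation, C–H reductive elimination) replaces OTf by H at C3' without moving the alkene or touching the aldehyde and C1'.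

Step 11
Reactants: 20 (1R,2S)-2-(Ar-methyl)-1,3-dimethylcyclohex-3-ene-1-carbaldehyde
Product: 22 5-[(4-methoxybenzyl)oxy]-1,3-bis(methoxymethoxy)-2-{[(1R)-2,6,6-trimethylcyclohex-2-en-1-yl]methyl}benzene, via hydrazone 21 (not isolated)
Conditions: N2H4·H2O, diethylene glycol, 130 °C; KOH, 195 °C
Reagents that add atoms: none
Why: Wolff–Kishner reduction (Huang–Minlon procedure) of the hindered, non-enolisable aldehyde turns formyl into the second methyl group on C6', while C1'–H is not acidic and the aryl ethers and the isolated alkene are stable to hydroxide.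

Step 12
Reactants: 23 methyl glycolate
Product: 24 methyl 2-(methoxymethoxy)acetate
Conditions: MOMCl, i-Pr2NEt, CH2Cl2, 0 °C → rt
Reagents that add atoms: chloromethyl methyl ether, COCCl
Why: O-alkylation of the primary alcohol installs the same acetal that protects the phenols, so that the future 3-OH is released in the final deprotection.

Step 13
Reactants: 24 methyl 2-(methoxymethoxy)acetate; 25 N,O-dimethylhydroxylamine hydrochloride
Product: 27 N-methoxy-2-(methoxymethoxy)-N-methylacetamide, via chloromagnesium N-methoxy-N-methylamide 26 (not isolated)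
Conditions: i-PrMgCl, THF, −20 → 0 °C
Reagents that add atoms: none
Why: The magnesium amide formed in situ attacks the ester and the chelated tetrahedral adduct holds until work-up, giving the Weinreb amide directly.

Step 14
Reactants: 22 5-[(4-methoxybenzyl)oxy]-1,3-bis(methoxymethoxy)-2-{[(1R)-2,6,6-trimethylcyclohex-2-en-1-yl]methyl}benzene; 27 N-methoxy-2-(methoxymethoxy)-N-methylacetamide
Product: 29 1-{6-[(4-methoxybenzyl)oxy]-2,4-bis(methoxymethoxy)-3-{[(1R)-2,6,6-trimethylcyclohex-2-en-1-yl]methyl}phenyl}-2-(methoxymethoxy)ethan-1-one, via aryllithium 28 (not isolated)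
Conditions: n-BuLi, TMEDA, THF, −20 → 0 °C; 27, −78 → 0 °C; aq. NH4Cl
Reagents that add atoms: none
Why: Directed ortho-metalation at one of the two equivalent ring C–H positions (each flanked by OMOM and OPMB) followed by Weinreb ketone synthesis forms the C4–C4a bond, the chelated adduct preventing a second addition.

Step 15
Reactants: 29 1-{6-[(4-methoxybenzyl)oxy]-2,4-bis(methoxymethoxy)-3-{[(1R)-2,6,6-trimethylcyclohex-2-en-1-yl]methyl}phenyl}-2-(methoxymethoxy)ethan-1-one
Product: 30 1-{6-hydroxy-2,4-bis(methoxymethoxy)-3-{[(1R)-2,6,6-trimethylcyclohex-2-en-1-yl]methyl}phenyl}-2-(methoxymethoxy)ethan-1-one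
Conditions: DDQ, CH2Cl2/pH 7 buffer, 0 °C → rt
Reagents that add atoms: none
Why: Oxidative PMB cleavage (hydride abstraction at the 4-methoxybenzylic position, then hydrolysis) frees only the phenol destined to become O1; the MOM acetals and the isolated alkene are inert, and the new acyl group makes the A ring too electron-poor for its own benzylic CH2 to be oxidised.

Step 16
Reactants: 31 4-hydroxybenzoic acid
Product: 33 4-(methoxymethoxy)benzoic acid, via methoxymethyl ester 32 (not isolated)
Conditions: MOMCl, i-Pr2NEt, CH2Cl2, 0 °C → rt; LiOH, THF/MeOH/H2O, rt; 1 M HCl to pH 4, 0 °C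
Reagents that add atoms: chloromethyl methyl ether, COCCl
Why: Exhaustive alkylation gives the MOM ester/MOM ether, and hydroxide then cleaves only the ester, leaving the aryl acetal.

Step 17
Reactants: 30 1-{6-hydroxy-2,4-bis(methoxymethoxy)-3-{[(1R)-2,6,6-trimethylcyclohex-2-en-1-yl]methyl}phenyl}-2-(methoxymethoxy)ethan-1-one; 33 4-(methoxymethoxy)benzoic acid
Product: 34 3,5-bis(methoxymethoxy)-2-[(methoxymethoxy)acetyl]-4-{[(1R)-2,6,6-trimethylcyclohex-2-en-1-yl]methyl}phenyl 4-(methoxymethoxy)benzoate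
Conditions: DCC, DMAP (cat.), CH2Cl2, rt
Reagents that add atoms: none
Why: Steglich esterification acylates the single free phenol under neutral conditions that spare the four acetals.

Step 18
Reactants: 34 3,5-bis(methoxymethoxy)-2-[(methoxymethoxy)acetyl]-4-{[(1R)-2,6,6-trimethylcyclohex-2-en-1-yl]methyl}phenyl 4-(methoxymethoxy)benzoate
Product: 35 1-{6-hydroxy-2,4-bis(methoxymethoxy)-3-{[(1R)-2,6,6-trimethylcyclohex-2-en-1-yl]methyl}phenyl}-2-(methoxymethoxy)-3-[4-(methoxymethoxy)phenyl]propane-1,3-dione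
Conditions: LiHMDS, THF, −78 → 0 °C; aq. NH4Cl
Reagents that add atoms: none
Why: Baker–Venkataraman rearrangement, in which the ketone enolate attacks the neighbouring aryl ester (O → C aroyl transfer), forms the C2–C3 bond and returns the phenol.

Step 19
Reactants: 35 1-{6-hydroxy-2,4-bis(methoxymethoxy)-3-{[(1R)-2,6,6-trimethylcyclohex-2-en-1-yl]methyl}phenyl}-2-(methoxymethoxy)-3-[4-(methoxymethoxy)phenyl]propane-1,3-dione
Product: 36 3,5,7-tris(methoxymethoxy)-2-[4-(methoxymethoxy)phenyl]-6-{[(1R)-2,6,6-trimethylcyclohex-2-en-1-yl]methyl}-4H-chromen-4-one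
Conditions: NaOAc, AcOH, 90 °C
Reagents that add atoms: none
Why: Cyclodehydration (6-exo-trig hemiketalisation of the only free phenol onto the aroyl carbonyl, then loss of water) closes ring C under buffered conditions while the other ortho oxygen is still a MOM ether, so that only the 6-substituted flavonol can form.

Step 20
Reactants: 36 3,5,7-tris(methoxymethoxy)-2-[4-(methoxymethoxy)phenyl]-6-{[(1R)-2,6,6-trimethylcyclohex-2-en-1-yl]methyl}-4H-chromen-4-one
Product: 37 Ugonin G
Conditions: 3 M aq. HCl, MeOH, 45 °C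
Reagents that add atoms: none
Why: Acid-catalysed transacetalisation to methanol removes all four MOM groups under the mild conditions commonly used for prenylated polyphenols, which should leave the trisubstituted ring alkene and C1' untouched.

**Compound list**

1 | phloroglucinol (benzene-1,3,5-triol) | Oc1cc(O)cc(O)c1 | starting material
2 | 3,5-bis(methoxymethoxy)phenol | COCOc1cc(O)cc(OCOC)c1 | intermediate
3 | 1-[(4-methoxybenzyl)oxy]-3,5-bis(methoxymethoxy)benzene | COCOc1cc(OCOC)cc(OCc2ccc(OC)cc2)c1 | intermediate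
4 | allyl bromide | C=CCBr | starting material
5 | {4-[(4-methoxybenzyl)oxy]-2,6-bis(methoxymethoxy)phenyl}lithium | [Li]c1c(OCOC)cc(OCc2ccc(OC)cc2)cc1OCOC | intermediate
6 | 2-allyl-5-[(4-methoxybenzyl)oxy]-1,3-bis(methoxymethoxy)benzene | C=CCc1c(OCOC)cc(OCc2ccc(OC)cc2)cc1OCOC | intermediate
7 | 3-{4-[(4-methoxybenzyl)oxy]-2,6-bis(methoxymethoxy)phenyl}propane-1,2-diol (racemic) | OCC(O)Cc1c(OCOC)cc(OCc2ccc(OC)cc2)cc1OCOC | intermediate
8 | 2-{4-[(4-methoxybenzyl)oxy]-2,6-bis(methoxymethoxy)phenyl}acetaldehyde | O=CCc1c(OCOC)cc(OCc2ccc(OC)cc2)cc1OCOC | intermediate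
9 | 3-bromobutan-2-one | CC(=O)C(C)Br | starting material
10 | triphenylphosphine | c1ccc(P(c2ccccc2)c2ccccc2)cc1 | starting material
11 | (3-oxobutan-2-yl)triphenylphosphonium bromide | CC(=O)C(C)[P+](c1ccccc1)(c1ccccc1)c1ccccc1.[Br-] | intermediate
12 | 3-(triphenyl-λ5-phosphanylidene)butan-2-one | CC(=O)C(C)=P(c1ccccc1)(c1ccccc1)c1ccccc1 | intermediate
13 | (E)-5-{4-[(4-methoxybenzyl)oxy]-2,6-bis(methoxymethoxy)phenyl}-3-methylpent-3-en-2-one | CC(=O)/C(C)=C/Cc1c(OCOC)cc(OCc2ccc(OC)cc2)cc1OCOC | intermediate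
14 | lithium (E)-5-{4-[(4-methoxybenzyl)oxy]-2,6-bis(methoxymethoxy)phenyl}-3-methylpenta-1,3-dien-2-olate | [Li]OC(=C)/C(C)=C/Cc1c(OCOC)cc(OCc2ccc(OC)cc2)cc1OCOC | intermediate
15 | (E)-{[5-{4-[(4-methoxybenzyl)oxy]-2,6-bis(methoxymethoxy)phenyl}-3-methylpenta-1,3-dien-2-yl]oxy}triisopropylsilane | C=C(O[Si](C(C)C)(C(C)C)C(C)C)/C(C)=C/Cc1c(OCOC)cc(OCc2ccc(OC)cc2)cc1OCOC | intermediate
16 | methacrolein | CC(=C)C=O | starting material
17 | (1R,2S)-2-({4-[(4-methoxybenzyl)oxy]-2,6-bis(methoxymethoxy)phenyl}methyl)-1,3-dimethyl-4-[(triisopropylsilyl)oxy]cyclohex-3-ene-1-carbaldehyde (formyl cis to arylmethyl) | CC1=C(O[Si](C(C)C)(C(C)C)C(C)C)CC[C@@](C)(C=O)[C@H]1Cc1c(OCOC)cc(OCc2ccc(OC)cc2)cc1OCOC | intermediate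
18 | caesium (3S,4R)-4-formyl-3-({4-[(4-methoxybenzyl)oxy]-2,6-bis(methoxymethoxy)phenyl}methyl)-2,4-dimethylcyclohex-1-en-1-olate | CC1=C([O-])CC[C@@](C)(C=O)[C@H]1Cc1c(OCOC)cc(OCc2ccc(OC)cc2)cc1OCOC.[Cs+] | intermediate
19 | (3S,4R)-4-formyl-3-({4-[(4-methoxybenzyl)oxy]-2,6-bis(methoxymethoxy)phenyl}methyl)-2,4-dimethylcyclohex-1-en-1-yl trifluoromethanesulfonate | CC1=C(OS(=O)(=O)C(F)(F)F)CC[C@@](C)(C=O)[C@H]1Cc1c(OCOC)cc(OCc2ccc(OC)cc2)cc1OCOC | intermediate
20 | (1R,2S)-2-({4-[(4-methoxybenzyl)oxy]-2,6-bis(methoxymethoxy)phenyl}methyl)-1,3-dimethylcyclohex-3-ene-1-carbaldehyde | CC1=CCC[C@@](C)(C=O)[C@H]1Cc1c(OCOC)cc(OCc2ccc(OC)cc2)cc1OCOC | intermediate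
21 | hydrazone of 20, (1R,2S) | CC1=CCC[C@@](C)(C=NN)[C@H]1Cc1c(OCOC)cc(OCc2ccc(OC)cc2)cc1OCOC | intermediate
22 | 5-[(4-methoxybenzyl)oxy]-1,3-bis(methoxymethoxy)-2-{[(1R)-2,6,6-trimethylcyclohex-2-en-1-yl]methyl}benzene | CC1=CCCC(C)(C)[C@H]1Cc1c(OCOC)cc(OCc2ccc(OC)cc2)cc1OCOC | intermediate
23 | methyl glycolate | COC(=O)CO | starting material
24 | methyl 2-(methoxymethoxy)acetate | COCOCC(=O)OC | intermediate
25 | N,O-dimethylhydroxylamine hydrochloride | CNOC.Cl | starting material
26 | chloromagnesium N-methoxy-N-methylamide | CON(C)[Mg]Cl | intermediate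
27 | N-methoxy-2-(methoxymethoxy)-N-methylacetamide | COCOCC(=O)N(C)OC | intermediate
28 | {6-[(4-methoxybenzyl)oxy]-2,4-bis(methoxymethoxy)-3-{[(1R)-2,6,6-trimethylcyclohex-2-en-1-yl]methyl}phenyl}lithium | CC1=CCCC(C)(C)[C@H]1Cc1c(OCOC)c([Li])c(OCc2ccc(OC)cc2)cc1OCOC | intermediate
29 | 1-{6-[(4-methoxybenzyl)oxy]-2,4-bis(methoxymethoxy)-3-{[(1R)-2,6,6-trimethylcyclohex-2-en-1-yl]methyl}phenyl}-2-(methoxymethoxy)ethan-1-one | CC1=CCCC(C)(C)[C@H]1Cc1c(OCOC)c(C(=O)COCOC)c(OCc2ccc(OC)cc2)cc1OCOC | intermediate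
30 | 1-{6-hydroxy-2,4-bis(methoxymethoxy)-3-{[(1R)-2,6,6-trimethylcyclohex-2-en-1-yl]methyl}phenyl}-2-(methoxymethoxy)ethan-1-one | CC1=CCCC(C)(C)[C@H]1Cc1c(OCOC)c(C(=O)COCOC)c(O)cc1OCOC | intermediate
31 | 4-hydroxybenzoic acid | O=C(O)c1ccc(O)cc1 | starting material
32 | methoxymethyl 4-(methoxymethoxy)benzoate | COCOC(=O)c1ccc(OCOC)cc1 | intermediate
33 | 4-(methoxymethoxy)benzoic acid | COCOc1ccc(C(=O)O)cc1 | intermediate
34 | 3,5-bis(methoxymethoxy)-2-[(methoxymethoxy)acetyl]-4-{[(1R)-2,6,6-trimethylcyclohex-2-en-1-yl]methyl}phenyl 4-(methoxymethoxy)benzoate | CC1=CCCC(C)(C)[C@H]1Cc1c(OCOC)c(C(=O)COCOC)c(OC(=O)c2ccc(OCOC)cc2)cc1OCOC | intermediate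
35 | 1-{6-hydroxy-2,4-bis(methoxymethoxy)-3-{[(1R)-2,6,6-trimethylcyclohex-2-en-1-yl]methyl}phenyl}-2-(methoxymethoxy)-3-[4-(methoxymethoxy)phenyl]propane-1,3-dione (C2 unassigned; keto/enol/hemiketal mixture) | CC1=CCCC(C)(C)[C@H]1Cc1c(OCOC)c(C(=O)C(OCOC)C(=O)c2ccc(OCOC)cc2)c(O)cc1OCOC | intermediate
36 | 3,5,7-tris(methoxymethoxy)-2-[4-(methoxymethoxy)phenyl]-6-{[(1R)-2,6,6-trimethylcyclohex-2-en-1-yl]methyl}-4H-chromen-4-one | CC1=CCCC(C)(C)[C@H]1Cc1c(OCOC)cc2oc(-c3ccc(OCOC)cc3)c(OCOC)c(=O)c2c1OCOC | intermediate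
37 | Ugonin G, 3,5,7-trihydroxy-2-(4-hydroxyphenyl)-6-{[(1R)-2,6,6-trimethylcyclohex-2-en-1-yl]methyl}-4H-chromen-4-one | CC1=CCCC(C)(C)[C@H]1Cc1c(O)cc2oc(-c3ccc(O)cc3)c(O)c(=O)c2c1O | target

**Step count**

Total: 20 steps. Longest linear sequence: 16 steps (1–4, 6–11, 14, 15, 17–20); steps 5, 12, 13 and 16 prepare the ylide, the Weinreb amide and the aroyl partner.

**Steps most likely to fail**

Step 8. The catalyst may discriminate poorly between the enal faces or between endo and exo approach of this trisubstituted diene, and the cationic Lewis acid may instead trigger protodesilylation or a stepwise Mukaiyama–Michael addition. The fallback builds the quaternary carbon in two stages. Setting out from 15, the same oxazaborolidinium catalysis (catalyst antipode chosen by the two-point α-C–H···O binding model for acrylates) would be run with 2,2,2-trifluoroethyl acrylate, a dienophile with a dependable endo preference, to give the trifluoroethyl ester adduct F1. Enolate methylation (LDA, MeI, −78 °C), expected anti to the neighbouring arylmethyl group, would give the α-methylated ester F2. LiAlH4 would reduce it to the primary alcohol F3, and buffered Dess–Martin oxidation brings the route back to 17.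

Step 9. The unmasked enolate may be consumed by aldol capture or by retro-Michael ring opening through the free formyl group, which would also erode C1'. The fallback removes the carbonyl before the enolate is generated. Setting out from 17, TsNHNH2 in EtOH would give the tosylhydrazone F4. Catecholborane followed by NaOAc·3H2O (Kabalka deoxygenation) would give the gem-dimethyl silyl enol ether F5. CsF/PhNTf2 would then give the gem-dimethyl enol triflate F6, and Pd/formate reduction returns the route to 22, bypassing 19–21.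

Step 20. Under protic acid the freed C5/C7 phenols may add across the C2'=C3' alkene (chroman-type ring closure), or the double bond may migrate. The fallback never exposes free phenols to acid. Setting out from 36, Ac2O with catalytic Sc(OTf)3 would exchange each aryl MOM ether for an acetate to give the flavonol tetraacetate F7, and K2CO3 in MeOH at 0 °C then returns the route to 37.

**Further compounds**

F1 | step 8 | 2,2,2-trifluoroethyl (1R,2R)-2-({4-[(4-methoxybenzyl)oxy]-2,6-bis(methoxymethoxy)phenyl}methyl)-3-methyl-4-[(triisopropylsilyl)oxy]cyclohex-3-ene-1-carboxylate | CC1=C(O[Si](C(C)C)(C(C)C)C(C)C)CC[C@@H](C(=O)OCC(F)(F)F)[C@H]1Cc1c(OCOC)cc(OCc2ccc(OC)cc2)cc1OCOC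
F2 | step 8 | 2,2,2-trifluoroethyl (1R,2S)-2-({4-[(4-methoxybenzyl)oxy]-2,6-bis(methoxymethoxy)phenyl}methyl)-1,3-dimethyl-4-[(triisopropylsilyl)oxy]cyclohex-3-ene-1-carboxylate | CC1=C(O[Si](C(C)C)(C(C)C)C(C)C)CC[C@@](C)(C(=O)OCC(F)(F)F)[C@H]1Cc1c(OCOC)cc(OCc2ccc(OC)cc2)cc1OCOC
F3 | step 8 | [(1R,2R)-2-({4-[(4-methoxybenzyl)oxy]-2,6-bis(methoxymethoxy)phenyl}methyl)-1,3-dimethyl-4-[(triisopropylsilyl)oxy]cyclohex-3-en-1-yl]methanol | CC1=C(O[Si](C(C)C)(C(C)C)C(C)C)CC[C@@](C)(CO)[C@H]1Cc1c(OCOC)cc(OCc2ccc(OC)cc2)cc1OCOC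
F4 | step 9 | (E)-N'-{[(1R,2R)-2-({4-[(4-methoxybenzyl)oxy]-2,6-bis(methoxymethoxy)phenyl}methyl)-1,3-dimethyl-4-[(triisopropylsilyl)oxy]cyclohex-3-en-1-yl]methylidene}-4-methylbenzenesulfonohydrazide | CC1=C(O[Si](C(C)C)(C(C)C)C(C)C)CC[C@@](C)(/C=N/NS(=O)(=O)c2ccc(C)cc2)[C@H]1Cc1c(OCOC)cc(OCc2ccc(OC)cc2)cc1OCOC
F5 | step 9 | triisopropyl{[(3R)-3-({4-[(4-methoxybenzyl)oxy]-2,6-bis(methoxymethoxy)phenyl}methyl)-2,4,4-trimethylcyclohex-1-en-1-yl]oxy}silane | CC1=C(O[Si](C(C)C)(C(C)C)C(C)C)CCC(C)(C)[C@H]1Cc1c(OCOC)cc(OCc2ccc(OC)cc2)cc1OCOC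
F6 | step 9 | (3R)-3-({4-[(4-methoxybenzyl)oxy]-2,6-bis(methoxymethoxy)phenyl}methyl)-2,4,4-trimethylcyclohex-1-en-1-yl trifluoromethanesulfonate | CC1=C(OS(=O)(=O)C(F)(F)F)CCC(C)(C)[C@H]1Cc1c(OCOC)cc(OCc2ccc(OC)cc2)cc1OCOC
F7 | step 20 | 2-[4-(acetyloxy)phenyl]-4-oxo-6-{[(1R)-2,6,6-trimethylcyclohex-2-en-1-yl]methyl}-4H-chromene-3,5,7-triyl triacetate | CC1=CCCC(C)(C)[C@H]1Cc1c(OC(C)=O)cc2oc(-c3ccc(OC(C)=O)cc3)c(OC(C)=O)c(=O)c2c1OC(C)=O
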